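## Structural features

The target 11 is a 1H-indole, in which a benzene ring (C3a, C4, C5, C6, C7, C7a) is fused along the C3a–C7a bond to a pyrrole ring (N1, C2, C3, C3a, C7a). The molecule is flat and has no stereocentre, so no stereocentres stand next to each other and nothing has to be controlled in space. Bromine sits on the adjacent pyrrole carbons C2 and C3 and on C6 of the benzene ring, which is para to C3a and meta to C7a, while N1 keeps its hydrogen. The fragile part is the N–H 2,3-dibromopyrrole unit, an electron-rich bromo-enamine that is expected to suffer from acid, light and air, and all three C–Br bonds exclude organolithium bases, dissolving metals and zerovalent palladium once they are in place. The real difficulty is therefore regiochemistry and timing, not skeleton: an electrophile attacks an indole at C3 first and at C2 less cleanly, C5 and C6 compete on the benzene ring, and C2 lithiation is closed by the bromine at C6. The key step exploits the para relationship between C6 and C3a: the aryl ring of an open-chain precursor is then 1,4-disubstituted, its two C–H positions ortho to the side chain are identical, and closure of N1 onto either one (the future C7a) can give only the 6-bromo isomer. The ester that this precursor carries on the future C2 marks that carbon for a later ipso exchange of carboxylate for bromine.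

## Logic of the disconnections

**11 ⇒ 9.** The C2–Br and C3–Br bonds are cut together; C3 goes back to C–H and C2 to C–CO2H. Both bromines can then enter as electrophilic bromine, at C3 by ordinary substitution and at C2 by ipso attack on a carboxylate that leaves as a gas, so no C2 metalation is needed beside the C6 bromide. The gain is that the sensitive dibromopyrrole unit is absent from every compound but the last, and the C2 problem becomes a carboxyl group that the ring synthesis supplies anyway. The forward step must deliver two bromine equivalents and no more, pass through 10 in the flask, and run under non-acidic conditions that 11 survives.

**9 ⇒ 8.** The acyl C–OH bond is exchanged for C–OMe, a change of functional group only. The ester is wanted earlier because it acidifies the α-position for the condensation, stabilises the azide-bearing double bond by conjugation, and is inert to heat. Nothing is gained in skeleton; the acid simply stays masked until the last step needs it. The forward step must cleave the ester without touching the aryl bromide or the indole ring.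

**8 ⇒ 6.** The N1–C7a bond is cut, which opens the pyrrole ring and leaves a benzene ring with a three-carbon side chain whose future C2 bears nitrogen as an azide. The cut is placed there because C7a is one of two equivalent ortho carbons of a para-substituted ring, so the regiochemistry of ring closure is not in question. The gain is a bicycle reduced to a monocyclic arene, with N1, C2 and the C2 carboxyl handle all in one side chain. The forward step must bring the nitrogen to the nitrene level by loss of dinitrogen, leave the C–Br bond alone, and let the intramolecular closure outrun bimolecular paths, which calls for dilution.

**6 ⇒ 3 + 4.** The C=C bond between the future C2 and C3 is cut. This is the retron of an aldol condensation and divides 6 into an aromatic aldehyde that already holds the bromine in the right place and a two-carbon azido ester. The gain is two small fragments and no regiochemical question at all. The forward step must form the ester enolate of 3 at a temperature at which the azide survives, and must dehydrate 5 in the same flask; the geometry of the double bond is not critical, because the thermolysis funnels both isomers through 7.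

**3 ⇒ 1 + 2.** The C–N bond is cut to an α-bromo ester and azide ion. The reason is the ease of substitution at a carbon next to an ester; the gain is two bulk chemicals. The forward step must be run so that 3, a small and energetic azide, is never isolated neat.

## Other disconnections considered

Alternative 1: The cut runs through N1–C2 and C3–Br and opens the pyrrole ring to N-[5-bromo-2-(bromoethynyl)phenyl]-4-methylbenzenesulfonamide A2, which goes back to 5-bromo-2-iodoaniline A3. In the forward key step an electrophilic bromine source (NBS, or CuBr2 as a divalent copper halide) would activate the bromoalkyne of A2, the sulfonamide nitrogen would add 5-endo-dig to the bromine-bearing alkyne carbon, and C3 would take up bromine, giving 2,3,6-tribromo-1-tosyl-1H-indole A1.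
- In its favour: C2–Br comes in with the alkyne and C3–Br arrives during ring closure, so neither pyrrole bromine depends on substitution of a finished indole. No azide is used, and the closure would run near room temperature. On thermal hazard and on regiochemical certainty at C2 and C3 this alternative is the better plan.
- Against it: A2 would have to be built from A3 by an iodide-selective Sonogashira coupling (PdCl2(PPh3)2, CuI), N-sulfonylation and bromination of the alkyne terminus, so zerovalent palladium would meet the C–Br bond that must survive. Simple addition of bromine across the triple bond competes with the 5-endo closure. The tosyl group must finally be removed from A1, and the nucleophilic or reducing conditions for that threaten C2–Br (addition–elimination at C2 of an N-sulfonyl 2-haloindole) or all three C–Br bonds.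
- Comparison: on structure the two plans are equal, since both take C6–Br from a commercial arene. On mechanism the alternative is ionic and mild, against a nitrene at 140 °C in the chosen plan. On step count they are about equal, five steps from A3 against five. The chosen plan ends with the bromination itself and needs no protecting group, whereas the alternative ends with a deprotection of A1, its most sensitive compound.

Alternative 2: The cut removes C3a–C7a and C4–C5, so the benzene ring is taken apart, leading back to methyl (4-bromo-2-oxo-2H-pyran-6-yl)(but-3-yn-1-yl)carbamate A5. In the forward key step, heating A5 in 1,2-dichlorobenzene would bring about an intramolecular Diels–Alder reaction of the pyrone diene with the tethered terminal alkyne, followed by cycloreversion with extrusion of the lactone bridge as carbon dioxide, to give methyl 6-bromoindoline-1-carboxylate A4.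
- In its favour: two C–C bonds and both rings are formed in one operation, which is more bond construction per step than the chosen key step offers, and on that count it is the better step. The bromine position is fixed by C4 of the pyrone with no isomer possible, and no azide is needed.
- Against it: the brominated benzene ring is a bulk chemical in the chosen plan, so building it is over-construction. A5 requires a pyrone that carries bromine at C4 and nitrogen at C6, which is itself a multi-step problem. A4 is an N-acyl indoline, so dehydrogenation, carbamate removal and both pyrrole brominations would still follow, the last without any handle at C2. An unactivated alkyne on a nitrogen-substituted pyrone is expected to need forcing temperatures.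
- Comparison: on structure the plans are equal in fixing C6. On mechanism both key steps are thermal, reagent-free and tolerant of C–Br, so they are equal there as well. On step economy the alternative is clearly longer, roughly double the five steps of the chosen plan once the preparation of A5 and the steps after A4 are counted.

Alternative 3: The cut is at C2–C3 and leads back to 4-bromo-2-isocyano-1-methylbenzene A7, which in turn goes back to 5-bromo-2-methylaniline A8. In the forward key step LiN(iPr)2 (LDA) would deprotonate the benzylic methyl group of A7, the carbanion would add to the isocyanide carbon to form C2–C3 (Ito–Saegusa indole synthesis), and work-up would give 6-bromo-1H-indole A6.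
- In its favour: A7 should be available from A8 by formylation and dehydration, the closure is fast at low temperature, and no azide is used. With a double bromination of A6 the target would be reached in four steps from A8, one fewer than the chosen plan, so on step count the alternative is better.
- Against it: a strong lithium amide and a benzyllithium must coexist with the aryl bromide of A7, so deprotonation next to bromine, followed by loss of LiBr or bromine migration, competes. A6 has no substituent at C2, so C2–Br must come from direct electrophilic bromination of the free pyrrole ring after C3 has been brominated, the least controlled way to make that bond. Isocyanides such as A7 are unpleasant to handle. A6 is also an article of commerce, so this ring construction from A8 adds little over buying it.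
- Comparison: on structure the plans are equal, since both rely on the para relationship between the bromine and the carbon that becomes C3a. On mechanism the chosen plan tolerates C–Br better, being thermal and metal-free where the alternative is anionic. On step economy the alternative is shorter by one step, and the chosen plan has the more controlled end game because of the carboxyl handle at C2.

Key step: step 3

Assumption on the chemistry: 11 is treated as acid-, light- and air-sensitive, so it is formed in the last step without an N-protecting group and handled cold under argon.

Remark on safety: 3 has a low carbon-to-nitrogen ratio and stays in solution throughout. NaN3 is kept away from acids, chlorinated solvents and heavy metals, and aqueous azide waste is destroyed with NaNO2 under acidification in a hood. Batches of 3 and 6 are kept small, and the thermolysis is run behind a shield by slow addition.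

Remark on structure: in 6 the azide and the aryl group lie on the same side of the double bond (Z), and a bromine para to the side chain of 6 maps onto C6 of 8 and of 11.

## Route

Step 1
Reactants: 1 methyl bromoacetate; 2 sodium azide
Product: 3 methyl azidoacetate
Conditions: NaN3 (1.2 equiv), Bu4NBr (5 mol %), H2O/MTBE, 20 °C; phase separation, MgSO4; kept as ca. 1 M MTBE solution
Reagents that add atoms: none
Why: SN2 displacement of the activated α-bromide by azide under phase-transfer catalysis should be fast at room temperature. The product stays in the MTBE layer and is assayed and used as that solution, never distilled or concentrated to dryness, which removes the main hazard of a small organic azide.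

Step 2
Reactants: 3 methyl azidoacetate; 4 4-bromobenzaldehyde
Product: 6 methyl (Z)-2-azido-3-(4-bromophenyl)acrylate, via aldol adduct 5 (not isolated)
Conditions: 3 (4 equiv), NaOMe (4 equiv), MeOH (MTBE co-solvent), −15 → 0 °C; ice-water work-up, product kept cold and dark
Reagents that add atoms: none
Why: Knoevenagel-type aldol condensation: methoxide forms the ester enolate of 3 at a temperature the azide tolerates, addition to the non-enolisable aldehyde 4 gives the alkoxide of 5, and E1cB loss of hydroxide gives the conjugated ester. The Z isomer (azide cis to aryl, ester trans to aryl) is the thermodynamically favoured one, and matching NaOMe/MeOH to the methyl ester rules out ester scrambling.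

Step 3
Reactants: 6 methyl (Z)-2-azido-3-(4-bromophenyl)acrylate
Product: 8 methyl 6-bromo-1H-indole-2-carboxylate, via 2H-azirine 7 (not isolated)
Conditions: xylenes, 140 °C (reflux), slow addition of a solution of 6, final ≤ 0.05 M, N2 sweep
Reagents that add atoms: none
Why: On heating, 6 loses N2 to give a singlet vinyl nitrene that is in equilibrium with 2H-azirine 7, so the geometry of the double bond of 6 no longer matters. The nitrene nitrogen, the C2=C3 double bond and the C3a=C7a bond of the arene make up a 1-azapentadienyl system that closes by a 6π, five-atom (1,5-) electrocyclisation, which forms the N1–C7a bond and the pyrrole ring. A 1,5-hydrogen shift from C7a to N1 then restores the benzene ring and gives the 1H-indole. The closest known reaction type is the Hemetsberger–Knittel indole-2-carboxylate synthesis from 2-azidocinnamates, of which this is a direct case. No stereocentre is formed. The step needs regioselectivity between the two ortho positions and chemoselectivity towards the C–Br bond: the first is secured by the 1,4-disubstituted ring, whose two ortho C–H sites are identical, so that only the 6-bromo isomer can arise, and the second by the absence of any metal, base or radical initiator. Slow addition into a large volume of boiling xylene keeps the standing concentration of 6 and 7 low, which favours the unimolecular closure over dimerisation and meters the release of nitrogen.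

Step 4
Reactants: 8 methyl 6-bromo-1H-indole-2-carboxylate
Product: 9 6-bromo-1H-indole-2-carboxylic acid
Conditions: LiOH·H2O (3 equiv), THF/MeOH/H2O, 40 °C; then 1 M HCl to pH 2, filtration
Reagents that add atoms: lithium hydroxide monohydrate, O.[Li+].[OH-]
Why: Saponification (hydroxide addition–elimination at the ester carbonyl) of an aryl-conjugated methyl ester is routine. The aryl bromide and the indole N–H are inert to aqueous LiOH, and the acid should precipitate on acidification.

Step 5
Reactants: 9 6-bromo-1H-indole-2-carboxylic acid
Product: 11 2,3,6-tribromo-1H-indole, via 3,6-dibromo-1H-indole-2-carboxylic acid 10 (not isolated)
Conditions: NBS (2.05 equiv, in portions), LiOAc (0.2 equiv), DMF, −10 → 20 °C, dark, Ar; cold aq. Na2S2O3/NaHCO3; fast chromatography on Et3N-washed silica, storage at −20 °C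
Reagents that add atoms: N-bromosuccinimide, O=C1CCC(=O)N1Br
Why: The first equivalent of NBS should brominate C3, the most nucleophilic carbon, by electrophilic aromatic substitution to give 10. The second should attack C2 ipso to the carboxylate, and the resulting cation collapses by loss of CO2 instead of a proton (halodecarboxylation of a heteroaromatic acid, a Hunsdiecker-type ipso substitution). No organometallic reagent is involved, so the C6 bromide and the free N–H are untouched.

## Compound list

1 | methyl bromoacetate | COC(=O)CBr | starting material
2 | sodium azide | [Na+].[N-]=[N+]=[N-] | starting material
3 | methyl azidoacetate (used as a solution) | COC(=O)CN=[N+]=[N-] | intermediate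
4 | 4-bromobenzaldehyde | O=Cc1ccc(Br)cc1 | starting material
5 | methyl 2-azido-3-(4-bromophenyl)-3-hydroxypropanoate (aldol adduct, racemic mixture of diastereomers, formed in the flask as its sodium alkoxide, not isolated) | COC(=O)C(N=[N+]=[N-])C(O)c1ccc(Br)cc1 | intermediate
6 | methyl (Z)-2-azido-3-(4-bromophenyl)acrylate (azide and aryl cis) | COC(=O)/C(N=[N+]=[N-])=C/c1ccc(Br)cc1 | intermediate
7 | methyl 2-(4-bromophenyl)-2H-azirine-3-carboxylate (racemic, formed in the flask, not isolated) | COC(=O)C1=NC1c1ccc(Br)cc1 | intermediate
8 | methyl 6-bromo-1H-indole-2-carboxylate | COC(=O)c1cc2ccc(Br)cc2[nH]1 | intermediate
9 | 6-bromo-1H-indole-2-carboxylic acid | OC(=O)c1cc2ccc(Br)cc2[nH]1 | intermediate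
10 | 3,6-dibromo-1H-indole-2-carboxylic acid (formed in the flask, not isolated) | OC(=O)c1[nH]c2cc(Br)ccc2c1Br | intermediate
11 | 2,3,6-tribromo-1H-indole | Brc1ccc2c(Br)c(Br)[nH]c2c1 | target

## Step count and least certain steps

Total step count: 5. Longest linear sequence: 5 steps (1 → 3 → 6 → 8 → 9 → 11).

**Step 3 (key step).** The most likely failure is diversion of the reactive intermediates. If 6 or 7 builds up in the hot solution, azirine dimerisation, attack of the nitrene on a second molecule and charring compete with the unimolecular closure, and nitrogen is released in a surge. Fallback, setting out from 6: nitrene transfer catalysed by Rh2(O2CC3F7)4 (dirhodium tetrakis(heptafluorobutyrate), 3–5 mol %) in toluene at 40–60 °C. Here a rhodium-bound nitrenoid, not a free nitrene or azirine, aminates the ortho C–H bond, and the aryl bromide is inert to divalent rhodium carboxylates. The fallback comes back to the route at 8 and makes no new compound (entry F0).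

**Step 5.** Two things may go wrong. Over-bromination is the first: a third bromine equivalent attacking C3 of the product would give a 3,3-dibromoindolenine that hydrolyses to oxindole-type material on work-up. The second is sluggish ipso substitution, because C2 of 10 is deactivated by the C3 bromine and the carboxyl group; the sensitive product would then sit in the mixture long enough to lose or shift bromine. Fallback, setting out from 9: the carboxyl group is first removed on its own, with Ag2CO3 (10 mol %) and AcOH (catalytic) in DMSO at 120 °C, which should protodecarboxylate 9 to 6-bromo-1H-indole F1. F1 would then be treated with NBS (2.0 equiv) on silica gel in CH2Cl2 at 0 °C in the dark. Bromination at C3 should give 3,6-dibromo-1H-indole F2 in the flask, and a second bromination at C2, by C3 attack and 1,2-shift of bromine, comes back to the route at 11.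

**Step 2.** The enolate of 3 can expel N2 before it meets the aldehyde, and the E1cB dehydration can stall, so that 5 and hydrolysed material accompany 6. Fallback, setting out from 3 and 4: carbon–carbon bond formation and elimination are separated. The addition is stopped at the aldol stage (NaOMe, MeOH, −30 °C, cold AcOH quench) and 5 is isolated. 5 is then treated with MsCl and Et3N in CH2Cl2 at 0 °C to give the mesylate methyl 2-azido-3-(4-bromophenyl)-3-[(methylsulfonyl)oxy]propanoate F3, which should lose methanesulfonate by base-induced elimination in the same flask and come back to the route at 6.

## Further compounds

F0 | step 3 | none | none
F1 | step 5 | 6-bromo-1H-indole | Brc1ccc2cc[nH]c2c1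
F2 | step 5 | 3,6-dibromo-1H-indole | Brc1ccc2c(Br)c[nH]c2c1
F3 | step 2 | methyl 2-azido-3-(4-bromophenyl)-3-[(methylsulfonyl)oxy]propanoate (racemic mixture of diastereomers) | COC(=O)C(N=[N+]=[N-])C(OS(C)(=O)=O)c1ccc(Br)cc1
A1 | alternative 1 | 2,3,6-tribromo-1-tosyl-1H-indole | Cc1ccc(cc1)S(=O)(=O)n1c(Br)c(Br)c2ccc(Br)cc21
A2 | alternative 1 | N-[5-bromo-2-(bromoethynyl)phenyl]-4-methylbenzenesulfonamide | Cc1ccc(cc1)S(=O)(=O)Nc1cc(Br)ccc1C#CBr
A3 | alternative 1 | 5-bromo-2-iodoaniline | Nc1cc(Br)ccc1I
A4 | alternative 2 | methyl 6-bromoindoline-1-carboxylate | COC(=O)N1CCc2ccc(Br)cc21
A5 | alternative 2 | methyl (4-bromo-2-oxo-2H-pyran-6-yl)(but-3-yn-1-yl)carbamate | COC(=O)N(CCC#C)C1=CC(Br)=CC(=O)O1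
A6 | alternative 3 | 6-bromo-1H-indole | Brc1ccc2cc[nH]c2c1
A7 | alternative 3 | 4-bromo-2-isocyano-1-methylbenzene | [C-]#[N+]c1cc(Br)ccc1C
A8 | alternative 3 | 5-bromo-2-methylaniline | Cc1ccc(Br)cc1N
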